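(The runs are simulated with made-up constants.)

Tuesday's flask is asked about at 8.0 d, 4.80 times its last reading at 40.0 h.

in all of them: gas 200 mM (held)

| charge | substrate | remark | time |
|---|---|---|---|
| Tuesday's | 1.5 M | the very flask that is asked about, followed so far |  |
| Friday's | 2.2 M | run made earlier |  |
| flask | 1.5 M |  | 8.0 d |

Tuesday's run (percent of the substrate charged)

| time / h | target / % | side product B / % | substrate / % |
|---|---|---|---|
| 6.00 | 23 | 0 | 56 |
| 12.0 | 53 | 3 | 12 |
| 15.0 | 62 | 0 | 2 |
| 20.0 | 70 | 6 | 4 |
| 30.0 | 74 | 13 | 0 |
| 40.0 | 76 | 16 | 0 |

Friday's run (percent of the substrate charged)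

| time / d | target / % | side product B / % | substrate / % |
|---|---|---|---|
| 0.625 | 47 | 0 | 17 |
| 1.04 | 71 | 4 | 1 |
| 1.67 | 72 | 15 | 0 |
| 2.50 | 68 | 8 | 0 |
| 3.00 | 71 | 13 | 0 |
| 5.00 | 74 | 12 | 2 |
| 8.00 | 69 | 13 | 0 |

(scatter of a reading: 2 percentage points)

- at the start none of the gas is in solution
- a reading or a percentage of target counts all its forms, free or not

- amount of target at 8.0 d, in percent of the substrate charged
- amount of side product B at 8.0 d, in percent of the substrate charged

Two chemists dispute this flask. The first holds that it has stopped, and the forecast is hers: 76% target and 14% side product B, on the ground that “Friday's run shows that both products are stable once formed.” Friday's flask reads target 72% at 1.67 d and 69% at 8.00 d.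

The second points to Tuesday's flask, where side product B rose by 3 percentage points between 30.0 h and 40.0 h, with substrate, the limiting reagent, reading 0%. She also finds 8 points of the charge unaccounted for at 40.0 h, books it on side product B and expects 24.0%.

My own reckoning counts half-lives. In Tuesday's flask side product B rose by 7 points, then by 3 points, over equal steps of 10.0 h. If each rise keeps that ratio of 0.429, itself a reading from these few points, the gap to the end value halves every 8.18 h, which I call the settling half-life. Then 18.6 of them lie between the last reading and the asked time, and hardly any of the gap survives, so on the stop I side with the first chemist. On the level I differ from the forecast: the same ratio adds 2.2 points, giving 18.2%, though a scatter of 2 points makes that loose.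

The simulation gives 72.3% target and 16.1% side product B, so the forecast holds within its margin, and the second chemist's figure is higher by 7.9 points. A flask still moving, as she holds, is what Tuesday's flask is early on: at 0.800 d intermediates A, B and C stand at 8.27%, 4.57% and 2.25%, and at 4.00 d they stand at 0%, 0% and 0%. That later time lies 6.85 settling half-lives after the last reading.

    substrate + partner → intermediate A (k = 0.0267 M⁻¹ min⁻¹)
    partner + intermediate A → intermediate B (k = 0.0115 M⁻¹ min⁻¹)
    substrate + partner → intermediate C (k = 0.0696 M⁻¹ min⁻¹)
    intermediate A → side product A (k = 7.44 × 10⁻⁴ min⁻¹)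
    intermediate B → side product B (k = 0.00298 min⁻¹)
    intermediate C → target (k = 0.00646 min⁻¹)
    gas ⇌ partner, rate k7*(csat - [partner]) (kL = 0.0114 min⁻¹)
    crystals ⇌ target, rate k8*(cs8 - [target]) while solid is left; crystals form when [target] > cs8 (solubility = 0.0960 M, k = 0.597 min⁻¹)

Tuesday's charge read at 5.0 d lies 9.78 settling half-lives after the last reading, so the reckoning puts hardly any of the gap there. It gives 72.3% target and 16.1% side product B.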